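## Analysis of the target

- Target 15 has no ring other than four benzene rings and no stereocenter. Ring A (3-hydroxy-5-methoxyphenyl) and ring B (a phenol) are joined by a CH2CH2 bridge to a bibenzyl, and ring B carries two 4-hydroxybenzyl groups.
- With B1 as the ring B carbon bearing the bridge, the 4-hydroxybenzyl groups sit at B2 and B6, the hydroxyl at B5, and B3 and B4 are CH. Four substituents stand side by side (B5, B6, B1, B2), and B6 is wedged between the hydroxyl and the bridge.
- The sensitive groups are the four free phenols, which oxidize easily as phenolates and activate every ring toward electrophiles. The single methyl ether of ring A must stay distinct from the ring A hydroxyl, and the two doubly benzylic CH2 groups are open to oxidation.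
- The difficulty is purely regiochemical. Two identical benzyl groups must go to B2 and to the crowded B6 and nowhere else. They must not go to B4 (the second ortho position of the ring B phenol), to the three CH positions of ring A (each ortho or para to two oxygen atoms), or to the hydroxyphenyl rings.
- The strategy rests on one feature: B6 is ortho and B2 is para to the B5 hydroxyl, and each benzylic carbon bound there carries a para-hydroxyphenyl group. This is the pattern left when the ring B phenolate is alkylated on carbon by the para-quinone methide 11 of 4-hydroxybenzyl alcohol 10.
- The B5 oxygen can therefore direct both C–C bonds, provided B4 is blocked and ring A is kept from reacting.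

## Retrosynthetic reasoning

**15 back to 13.** No skeletal bond is cut first. Two auxiliary groups are added in the retro direction: a bromine atom at B4 and a benzyl ether on the ring A hydroxyl, giving bromophenol 13. Without the bromine, B4 is the less hindered ortho position and would be alkylated before B6. Without the ether, ring A would ionize and compete. Both groups fall in a single catalytic hydrogenolysis (through 14), so together they cost one step at the end.

**13 back to 9 and two molecules of 10.** The bonds B2–CH2 and B6–CH2 are cut. The aryl–CH2 bonds on the far side of the same carbons are not chosen, because only the ring B carbons are ortho or para to an oxygen that can be turned into a phenolate donor. This reveals bibenzyl bromophenol 9 as the nucleophile and 10 as the precursor of the electrophile 11, with the monobenzylated phenol 12 in between. The gain is the whole carbon skeleton in one operation, in the oxidation state of the target, from an unprotected building block. The forward reaction must alkylate on carbon and not on oxygen, at B2 and at the hindered B6, and must leave ring A and the new phenol rings alone.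

**9 back to 8.** The saturated bridge is traced to the stilbene 8, because a double bond between the two rings is the easiest link to make convergently. The forward reduction must spare the C–Br bond and the benzyl ether. That rules out a heterogeneous metal-catalysed hydrogenation and calls for a metal-free hydrogen transfer.

**8 back to 7 and 6.** The double bond is cut to ylide 7 and aldehyde 6. Aldehyde 6 is bought with the full ring B pattern: its carbonyl carbon becomes the bridge carbon on B1, its hydroxyl is the B5 oxygen and its bromine is the B4 blocking atom. The geometry of the double bond does not matter.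

**7 back to 1.** Ylide 7 comes from phosphonium salt 5, which is traced by functional group interconversions through bromide 4, alcohol 3 and benzyl ether 2 to aldehyde 1. Aldehyde 1 already has the methoxy and hydroxyl groups of ring A differentiated. The benzylation comes first so that the phenol is masked through the whole sequence.

## Alternatives that were turned down

**Alternative 1: aryne acyl-alkylation at B1 and B6.**
- Disconnection: two neighbouring bonds of ring B, B1–CH2 of the bridge and B6–C of one benzyl group, are cut together and traced to an aryne.
- Forward key step: CsF would release the aryne from silyl triflate A2. The aryne would insert into the bond between the alpha carbon and the ketone carbon of beta-ketoester A3, giving aryl acetate A1 with the aroyl group at B6.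
- For: two vicinal C–C bonds form at the most crowded part of ring B. The alkoxy group next to the aryne steers the enolate carbon to the distal aryne carbon, and over-alkylation cannot occur. On site control it is stronger than the chosen route, which relies on innate phenolate reactivity.
- Against: A2 is itself a contiguously tetrasubstituted benzene that already holds the B2 benzyl group, and it would need a longer synthesis than the whole chosen route. In the aryne, the carbon the enolate must attack is flanked by that benzyl group, so sterics oppose the electronic bias. A1 is still far from the target: the diaryl ketone must be deoxygenated, and the ester carbon must become the second bridge carbon bearing ring A, which needs a ring A nucleophile and a second deoxygenation before global debenzylation.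
- Comparison: the chosen strategy gives up guaranteed regiochemistry but forms both benzylic bonds at the right oxidation state, with one protecting group, in 8 steps.

**Alternative 2: ring A built from an enone and malonate.**
- Disconnection: ring A is taken apart and ring B is left whole. The cyclohexane-1,3-dione A4 is traced to enone A5 and dimethyl malonate A6.
- Forward key step: the anion of A6 (NaOCH3) would add to the beta carbon of A5, and the methyl ketone would then close onto one ester to form the six-membered ring. Saponification and decarboxylation (NaOH, then HCl) would give A4. Its monomethyl enol ether, a vinylogous ester, would then be dehydrogenated to the 3-methoxy-5-alkylphenol.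
- For: the chemistry is classical and reliable, and the methoxy and hydroxyl groups of ring A emerge differentiated without a protecting group. On that point it is as strong as the chosen route.
- Against: the differentiation is not a problem here, because aldehyde 1 is bought with it. The key step builds the easy ring, while A5 must already contain ring B with both benzyl groups in place, which this plan does not address. The late dehydrogenation would also have to spare three benzyl ethers and two diarylmethane CH2 groups.
- Comparison: the chosen strategy spends its key step on the bonds that make the target hard and buys ring A.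

**Alternative 3: Catellani ortho-benzylation with Heck termination.**
- Disconnection: B2–CH2 and B1–CH= are cut, and stilbene A7 is traced to aryl iodide A8 (iodine at B1, benzyl group at B6), benzylic chloride A9 and ring A styrene A10.
- Forward key step: Pd(OAc)2, a triarylphosphine, norbornene A11 and Cs2CO3 would relay palladium from B1 to the free ortho carbon B2 through a palladacycle. A9 would alkylate there, A11 would be extruded, and a Heck reaction with A10 at B1 would close the sequence to A7. One hydrogenation would then saturate the stilbene and remove four benzyl groups.
- For: it is convergent, forms two C–C bonds, and fixes the positions by the iodine and the palladacycle. Site control and freedom from over-alkylation are stronger than in the chosen route.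
- Against: A8 already holds half of the problem, a benzyl group between iodine and a benzyloxy group, and needs several steps. An electron-rich benzylic chloride is a less secure partner for the palladacycle than a simple alkyl halide, since it can add to zerovalent palladium itself and then couple with A10 or with itself. The Heck termination must occur at an aryl–palladium centre with two ortho substituents. Three fragments and four benzyl ethers put the step count well above that of the chosen route.
- Comparison: the chosen strategy needs no transition-metal C–C coupling and runs as one linear sequence of 8 steps from two bought arenes and 10, at the price of depending on phenolate selectivity.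

Key step: step 7

Remark on the chemistry: stilbene 8 is expected as an E/Z mixture and is used as such, because step 6 removes the double bond. Compounds 1, 6 and 10 are taken as purchasable.

## Route

Step 1
Reactants: 1 3-hydroxy-5-methoxybenzaldehyde
Product: 2 3-(benzyloxy)-5-methoxybenzaldehyde
Conditions: BnBr, K2CO3, DMF, rt
Reagents that add atoms: benzyl bromide, BrCc1ccccc1
Why: Williamson ether synthesis: the phenolate formed by K2CO3 displaces bromide from benzyl bromide in an SN2 reaction, and the aldehyde is inert under these conditions.

Step 2
Reactants: 2 3-(benzyloxy)-5-methoxybenzaldehyde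
Product: 3 [3-(benzyloxy)-5-methoxyphenyl]methanol
Conditions: NaBH4, MeOH, 0 °C
Reagents that add atoms: none
Why: Hydride reduction of an aromatic aldehyde to the primary benzylic alcohol; the benzyl and methyl aryl ethers are inert to NaBH4.

Step 3
Reactants: 3 [3-(benzyloxy)-5-methoxyphenyl]methanol
Product: 4 1-(benzyloxy)-3-(bromomethyl)-5-methoxybenzene
Conditions: PBr3 (0.4 equiv), CH2Cl2, 0 °C
Reagents that add atoms: phosphorus tribromide, BrP(Br)Br
Why: Bromination of a primary benzylic alcohol through its phosphite ester, which bromide displaces in an SN2 reaction; at 0 °C the aryl ethers should survive.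

Step 4
Reactants: 4 1-(benzyloxy)-3-(bromomethyl)-5-methoxybenzene
Product: 5 [3-(benzyloxy)-5-methoxybenzyl]triphenylphosphonium bromide
Conditions: PPh3, toluene, reflux
Reagents that add atoms: triphenylphosphine, c1ccc(cc1)P(c1ccccc1)c1ccccc1
Why: SN2 quaternization of the phosphine by a benzylic bromide; the salt should precipitate from toluene and be collected by filtration.

Step 5
Reactants: 5 [3-(benzyloxy)-5-methoxybenzyl]triphenylphosphonium bromide, 6 4-bromo-3-hydroxybenzaldehyde
Product: 8 5-{2-[3-(benzyloxy)-5-methoxyphenyl]ethenyl}-2-bromophenol as E/Z mixture, via phosphonium ylide 7 (not isolated)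
Conditions: KOtBu (2.2 equiv), THF/DMF, 0 °C to rt
Reagents that add atoms: none
Why: Wittig olefination: one equivalent of KOtBu forms ylide 7 and a second converts 6 into its phenolate beforehand, so that no proton quenches the ylide; the phenolate is meta to the formyl group and does not deactivate it by conjugation, and the aryl bromide is inert to alkoxide and ylide. The semi-stabilized ylide should give both alkene isomers, which is of no consequence.

Step 6
Reactants: 8 5-{2-[3-(benzyloxy)-5-methoxyphenyl]ethenyl}-2-bromophenol as E/Z mixture
Product: 9 5-{2-[3-(benzyloxy)-5-methoxyphenyl]ethyl}-2-bromophenol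
Conditions: TsNHNH2 (excess), NaOAc, THF/H2O, reflux
Reagents that add atoms: none
Why: Diimide reduction: HN=NH released by thermal fragmentation of the sulfonyl hydrazide delivers two hydrogen atoms to the nonpolar C=C in a concerted syn transfer, and it attacks neither the C–Br bond nor the benzyl ether, both of which a palladium-catalysed hydrogenation would cleave.

Step 7
Reactants: 9 5-{2-[3-(benzyloxy)-5-methoxyphenyl]ethyl}-2-bromophenol, 10 4-hydroxybenzyl alcohol (2.4 equiv)
Product: 13 3-{2-[3-(benzyloxy)-5-methoxyphenyl]ethyl}-6-bromo-2,4-bis(4-hydroxybenzyl)phenol, via para-quinone methide 11 (not isolated), via 4-monobenzyl bromophenol 12 (not isolated)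
Conditions: K2CO3 (1.2 equiv), degassed H2O/1,4-dioxane, 100–110 °C, sealed vessel under Ar, 10 added in portions
Reagents that add atoms: none
Why: In the hot carbonate solution a small part of 10 is present as its phenolate, which expels hydroxide in a reversible 1,6-elimination to the para-quinone methide 11, a soft carbon electrophile that water only returns to 10. The phenolate of 9, fully formed because the ortho bromine makes this the most acidic phenol in the flask, adds to the exocyclic CH2 of 11 through its para carbon B2 in a vinylogous Michael (1,6-) addition, and tautomerization of the cyclohexadienone restores the aromatic ring in 12; the same sequence at the ortho carbon B6 then gives 13. The closest known reaction type is the base-mediated condensation of hydroxybenzyl alcohols with phenols that underlies phenol–formaldehyde resin formation, which also runs through quinone methides and phenolate carbon nucleophiles. No ring is closed and no stereocenter is created. The step needs site selectivity on ring B, which the substrate secures: B4 carries bromine and B3 is meta to the oxygen and receives no phenolate electron density, so B2 and B6 are the only nucleophilic carbons. It needs selectivity against ring A, which is held as two ethers, cannot ionize and is far less nucleophilic than a phenolate when no acid is present. It needs C- over O-alkylation: the aryl 4-hydroxybenzyl ether from O-attack still holds a para phenol and can return to 11, so it drains toward the irreversible C-alkylation that the protic medium favours. Alkylation of the hydroxyphenyl rings of 10, 12 and 13, which have only ortho positions free and are less ionized with this limited amount of base, is held back by keeping 10 near two equivalents and adding it in portions.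

Step 8
Reactants: 13 3-{2-[3-(benzyloxy)-5-methoxyphenyl]ethyl}-6-bromo-2,4-bis(4-hydroxybenzyl)phenol
Product: 15 3-[2-(3-hydroxy-5-methoxyphenyl)ethyl]-2,4-bis(4-hydroxybenzyl)phenol, via debrominated benzyl ether 14 (not isolated)
Conditions: H2 (1 atm), 10% Pd/C, NaOAc, MeOH/EtOAc, rt
Reagents that add atoms: none
Why: Palladium-catalysed hydrogenolysis: the aryl C–Br bond is expected to be reduced first (oxidative addition to zerovalent palladium, then hydride transfer, with NaOAc taking up HBr), followed by cleavage of the benzyl aryl ether; the diarylmethane CH2 groups have no leaving group and the methyl ether is inert, so both should persist.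

## Compound list

1 | 3-hydroxy-5-methoxybenzaldehyde | COc1cc(O)cc(C=O)c1 | starting material
2 | 3-(benzyloxy)-5-methoxybenzaldehyde | COc1cc(OCc2ccccc2)cc(C=O)c1 | intermediate
3 | [3-(benzyloxy)-5-methoxyphenyl]methanol | COc1cc(OCc2ccccc2)cc(CO)c1 | intermediate
4 | 1-(benzyloxy)-3-(bromomethyl)-5-methoxybenzene | COc1cc(OCc2ccccc2)cc(CBr)c1 | intermediate
5 | [3-(benzyloxy)-5-methoxybenzyl]triphenylphosphonium bromide | COc1cc(OCc2ccccc2)cc(C[P+](c2ccccc2)(c2ccccc2)c2ccccc2)c1.[Br-] | intermediate
6 | 4-bromo-3-hydroxybenzaldehyde | O=Cc1ccc(Br)c(O)c1 | starting material
7 | [3-(benzyloxy)-5-methoxybenzylidene]triphenylphosphorane (ylide, formed in the flask) | COc1cc(OCc2ccccc2)cc(C=P(c2ccccc2)(c2ccccc2)c2ccccc2)c1 | intermediate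
8 | 5-{2-[3-(benzyloxy)-5-methoxyphenyl]ethenyl}-2-bromophenol (E/Z mixture, double bond geometry not defined) | COc1cc(OCc2ccccc2)cc(C=Cc2ccc(Br)c(O)c2)c1 | intermediate
9 | 5-{2-[3-(benzyloxy)-5-methoxyphenyl]ethyl}-2-bromophenol | COc1cc(OCc2ccccc2)cc(CCc2ccc(Br)c(O)c2)c1 | intermediate
10 | 4-hydroxybenzyl alcohol | OCc1ccc(O)cc1 | starting material
11 | para-quinone methide, 4-methylidenecyclohexa-2,5-dien-1-one (formed in the flask) | C=C1C=CC(=O)C=C1 | intermediate
12 | 5-{2-[3-(benzyloxy)-5-methoxyphenyl]ethyl}-2-bromo-4-(4-hydroxybenzyl)phenol (formed in the flask) | COc1cc(OCc2ccccc2)cc(CCc2cc(O)c(Br)cc2Cc2ccc(O)cc2)c1 | intermediate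
13 | 3-{2-[3-(benzyloxy)-5-methoxyphenyl]ethyl}-6-bromo-2,4-bis(4-hydroxybenzyl)phenol | COc1cc(OCc2ccccc2)cc(CCc2c(Cc3ccc(O)cc3)cc(Br)c(O)c2Cc2ccc(O)cc2)c1 | intermediate
14 | 3-{2-[3-(benzyloxy)-5-methoxyphenyl]ethyl}-2,4-bis(4-hydroxybenzyl)phenol (formed in the flask) | COc1cc(OCc2ccccc2)cc(CCc2c(Cc3ccc(O)cc3)ccc(O)c2Cc2ccc(O)cc2)c1 | intermediate
15 | 3-[2-(3-hydroxy-5-methoxyphenyl)ethyl]-2,4-bis(4-hydroxybenzyl)phenol | COc1cc(O)cc(CCc2c(Cc3ccc(O)cc3)ccc(O)c2Cc2ccc(O)cc2)c1 | target

## Step count and risk

Total step count: 8. Longest linear sequence: 8 steps (1 to 15); 6 and 10 are bought and enter directly.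

**Step 7 (key step).**
- Risk: the second alkylation is most likely to stall. Once B2 has reacted, the remaining site B6 lies between the phenolate oxygen and the bridge, and the bromophenolate is a weaker carbon nucleophile than an alkylphenolate. Quinone methide 11 may then be consumed by the ortho carbons of the hydroxyphenyl rings of 10, 12 and 13, which means self-condensation of 10 and over-benzylation.
- Fallback (from 9, returning at 15): the two carbon atoms are introduced with the smallest electrophile and the aryl groups are added afterwards.
  - Compound 9 is treated with excess aqueous formaldehyde and NaOH at rt to 40 °C (Lederer–Manasse hydroxymethylation). This should place one CH2OH at each of the same two positions and give the bis(hydroxymethyl)phenol F1.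
  - Activated MnO2 in CHCl3 oxidizes the two benzylic alcohols to the hydroxy dialdehyde F2.
  - Excess 4-(benzyloxy)phenylmagnesium bromide in THF at 0 °C adds to both formyl groups (one equivalent is consumed by the phenol) to give the bis(diarylmethanol) F3 as a diastereomer mixture. The mixture is of no consequence because both carbinol centres are removed.
  - Hydrogenation over Pd/C in EtOAc/AcOH then cleaves the two doubly benzylic C–OH bonds, the three benzyl ethers and the C–Br bond in one operation and gives 15.

**Step 5.**
- Risk: proton transfer from incompletely ionized 6 may quench ylide 7, or the potassium salt of 6 may separate from the solvent, so that the olefination stays incomplete.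
- Fallback (from 6, returning at 8): the phenol is masked before the olefination.
  - Compound 6 is silylated (TBSCl, imidazole, DMF) to the silyl ether aldehyde F4.
  - F4 is combined with ylide 7, made from 5 with one equivalent of KOtBu in THF, to give the silyl stilbene F5 as an E/Z mixture.
  - Bu4NF in THF frees the phenol and gives 8. Premature loss of the silyl group would lead to 8 as well.

**Step 8.**
- Risk: bromide released in the first hydrogenolysis may slow the catalyst so that cleavage of the benzyl ether stays incomplete, or the debromination may stall, leaving brominated material that is hard to separate from 15.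
- Fallback (from 13, returning at 15): the two cleavages are separated and run without H2 gas; no new compound is made (F0).
  - Homogeneous hydrodebromination with Pd(OAc)2/PPh3 and HCO2Na in DMF at 80 °C gives 14, which is now isolated.
  - BCl3 with pentamethylbenzene in CH2Cl2 at −78 °C removes the benzyl group as a cation trapped by the scavenger, without touching the methyl ether, and gives 15.

**Step 6.**
- Risk: disproportionation of diimide may outrun its addition to the conjugated diaryl-substituted double bond, so that conversion stays incomplete and alkene and alkane, which are hard to separate, remain mixed.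
- Fallback (from 8, returning at 15): the saturation is moved to the end.
  - Compound 8 itself is taken through the conditions of step 7. Its phenolate has the same free positions B2 and B6, and the double bond, attached at B1 meta to the oxygen, receives no phenolate charge. This should give the bis-benzylated stilbene F6.
  - The final hydrogenation over Pd/C with NaOAc then reduces the double bond together with the C–Br and benzyl ether cleavage and gives 15.

## Further compounds

F1 | step 7 | 3-{2-[3-(benzyloxy)-5-methoxyphenyl]ethyl}-6-bromo-2,4-bis(hydroxymethyl)phenol | COc1cc(OCc2ccccc2)cc(CCc2c(CO)cc(Br)c(O)c2CO)c1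
F2 | step 7 | 2-{2-[3-(benzyloxy)-5-methoxyphenyl]ethyl}-5-bromo-4-hydroxybenzene-1,3-dicarbaldehyde | COc1cc(OCc2ccccc2)cc(CCc2c(C=O)cc(Br)c(O)c2C=O)c1
F3 | step 7 | 3-{2-[3-(benzyloxy)-5-methoxyphenyl]ethyl}-2,4-bis{[4-(benzyloxy)phenyl](hydroxy)methyl}-6-bromophenol (mixture of diastereomers, carbinol centres not defined) | COc1cc(OCc2ccccc2)cc(CCc2c(C(O)c3ccc(OCc4ccccc4)cc3)cc(Br)c(O)c2C(O)c2ccc(OCc3ccccc3)cc2)c1
F4 | step 5 | 4-bromo-3-[(tert-butyldimethylsilyl)oxy]benzaldehyde | CC(C)(C)[Si](C)(C)Oc1cc(C=O)ccc1Br
F5 | step 5 | (5-{2-[3-(benzyloxy)-5-methoxyphenyl]ethenyl}-2-bromophenoxy)(tert-butyl)dimethylsilane (E/Z mixture) | COc1cc(OCc2ccccc2)cc(C=Cc2ccc(Br)c(O[Si](C)(C)C(C)(C)C)c2)c1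
F0 | step 8 | none | none
F6 | step 6 | 3-{2-[3-(benzyloxy)-5-methoxyphenyl]ethenyl}-6-bromo-2,4-bis(4-hydroxybenzyl)phenol (E/Z mixture) | COc1cc(OCc2ccccc2)cc(C=Cc2c(Cc3ccc(O)cc3)cc(Br)c(O)c2Cc2ccc(O)cc2)c1
A1 | alternative 1 | methyl 2-{3-(benzyloxy)-6-[4-(benzyloxy)benzyl]-2-[4-(benzyloxy)benzoyl]phenyl}acetate | COC(=O)Cc1c(Cc2ccc(OCc3ccccc3)cc2)ccc(OCc2ccccc2)c1C(=O)c1ccc(OCc2ccccc2)cc1
A2 | alternative 1 | 3-(benzyloxy)-6-[4-(benzyloxy)benzyl]-2-(trimethylsilyl)phenyl trifluoromethanesulfonate | C[Si](C)(C)c1c(OCc2ccccc2)ccc(Cc2ccc(OCc3ccccc3)cc2)c1OS(=O)(=O)C(F)(F)F
A3 | alternative 1 | methyl 3-[4-(benzyloxy)phenyl]-3-oxopropanoate | COC(=O)CC(=O)c1ccc(OCc2ccccc2)cc1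
A4 | alternative 2 | 5-(2-{3-(benzyloxy)-2,6-bis[4-(benzyloxy)benzyl]phenyl}ethyl)cyclohexane-1,3-dione | O=C1CC(=O)CC(CCc2c(Cc3ccc(OCc4ccccc4)cc3)ccc(OCc3ccccc3)c2Cc2ccc(OCc3ccccc3)cc2)C1
A5 | alternative 2 | (3E)-6-{3-(benzyloxy)-2,6-bis[4-(benzyloxy)benzyl]phenyl}hex-3-en-2-one | CC(=O)/C=C/CCc1c(Cc2ccc(OCc3ccccc3)cc2)ccc(OCc2ccccc2)c1Cc1ccc(OCc2ccccc2)cc1
A6 | alternative 2 | dimethyl malonate | COC(=O)CC(=O)OC
A7 | alternative 3 | 1-(benzyloxy)-3-[(E)-2-{3-(benzyloxy)-2,6-bis[4-(benzyloxy)benzyl]phenyl}ethenyl]-5-methoxybenzene | COc1cc(OCc2ccccc2)cc(/C=C/c2c(Cc3ccc(OCc4ccccc4)cc3)ccc(OCc3ccccc3)c2Cc2ccc(OCc3ccccc3)cc2)c1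
A8 | alternative 3 | 1-(benzyloxy)-2-[4-(benzyloxy)benzyl]-3-iodobenzene | Ic1cccc(OCc2ccccc2)c1Cc1ccc(OCc2ccccc2)cc1
A9 | alternative 3 | 1-(benzyloxy)-4-(chloromethyl)benzene | ClCc1ccc(OCc2ccccc2)cc1
A10 | alternative 3 | 1-(benzyloxy)-3-ethenyl-5-methoxybenzene | COc1cc(OCc2ccccc2)cc(C=C)c1
A11 | alternative 3 | norbornene (bicyclo[2.2.1]hept-2-ene) | C1=CC2CCC1C2
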